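**Plan**

- Altisin is 2-(2,6-dimethoxyphenyl)-5-hydroxy-7,8-dimethoxy-4H-chromen-4-one. It has no stereocentre and no stereogenic double bond, so no stereochemistry has to be set.
- Enabling feature: ring A carries oxygen at C5 and C8, para to each other and flanking C4a/C8a. It is therefore the reduced form of a 2-acyl-1,4-benzoquinone in which C8a is an electrophilic CH carbon next to the acyl-bearing C4a.
- Cuts, in retrosynthetic order: the O8–CH3 bond; the O1–C8a bond of ring C (enol oxygen of a 1,3-diketone onto the quinone); the quinone back to a p-methoxyphenol; the C2–C3 bond (ketone enolate plus 2,6-dimethoxybenzoyl chloride).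
- Forward: rings A and B are bought, the C2–C3 bond joins them through the three-carbon chain, ring A is oxidised to the quinone with a two-electron oxidant that spares the enolised diketone, ring C closes, and the free 8-OH is methylated.

Key step: step 3

Remark: the 1,3-diketones of this route are drawn in the diketo form, although they should exist mainly as chelated enols; the enol oxygen on the carbon next to ring B is the nucleophile of step 3.

**Route**

Step 1
Reactants: 1 2'-hydroxy-4',5'-dimethoxyacetophenone; 2 2,6-dimethoxybenzoyl chloride
Product: 4 1-(2-hydroxy-4,5-dimethoxyphenyl)-3-(2,6-dimethoxyphenyl)propane-1,3-dione, via dilithium dianion of the acetophenone 3 (not isolated)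
Conditions: LiN(SiMe3)2 (3.2 equiv), THF, −78 → −10 °C; then 2 (1.0 equiv), −78 °C → rt; aq. HCl
Reagents that add atoms: none
Why: Claisen-type C-acylation of a ketone enolate by an acid chloride: in dianion 3 the enolate carbon is the most nucleophilic site, the chelated phenoxide being far less reactive, and the extra equivalent of LiN(SiMe3)2 turns the more acidic product into its diketonate at once so that it is not acylated again; this dianion protocol is established for 2,6-dimethoxybenzoyl chloride with other 2'-hydroxyacetophenones.

Step 2
Reactants: 4 1-(2-hydroxy-4,5-dimethoxyphenyl)-3-(2,6-dimethoxyphenyl)propane-1,3-dione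
Product: 5 1-(2,6-dimethoxyphenyl)-3-(4-methoxy-3,6-dioxocyclohexa-1,4-dien-1-yl)propane-1,3-dione
Conditions: PhI(OAc)2 (1.0 equiv), MeCN/H2O (4:1), 0 °C, 10 min; extractive work-up, crude 5 used at once
Reagents that add atoms: water, O
Why: Oxidative demethylation of a p-methoxyphenol by the trivalent iodine reagent PhI(OAc)2: two-electron oxidation of the phenol, addition of water at the methoxy-bearing para carbon and loss of methanol give the 2-acyl-5-methoxy-1,4-benzoquinone, and this oxidant, unlike a one-electron metal oxidant, attacks an enolised 1,3-diketone only slowly when no base is present.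

Step 3
Reactants: 5 1-(2,6-dimethoxyphenyl)-3-(4-methoxy-3,6-dioxocyclohexa-1,4-dien-1-yl)propane-1,3-dione
Product: 6 2-(2,6-dimethoxyphenyl)-5,8-dihydroxy-7-methoxy-4H-chromen-4-one
Conditions: NaOAc (1.0 equiv), degassed AcOH (0.01 M), rt, Ar
Reagents that add atoms: none
Why: Proposed new method: acetate acts as a general base while the enol oxygen on the carbon bearing ring B adds to C8a, the quinone CH carbon that is β to both the quinone carbonyl at C5 and the side-chain carbonyl at C4, which forms the O1–C8a bond; loss of the C8a proton and enolisation of the two ring carbonyls then aromatise ring A to the 5,8-hydroquinone. The closest known reaction type is the intramolecular oxa-Michael addition of a phenol to a 2-aroyl-1,4-benzoquinone that gives 1,4-dihydroxyxanthones, backed by the general preference of heteronucleophiles for C3 of 2-acyl-1,4-benzoquinones; an enol oxygen of a 1,3-diketone has not been used as the donor. Ring C closes in the 6-endo-trig mode, the same mode by which 2'-hydroxychalcones close to flavanones. No stereocentre is created, since C8a is sp2 again after tautomerisation. The step needs attack at C8a and not at C6, and attack through oxygen and not through carbon: C6 is the donor-substituted β-carbon of the vinylogous ester formed with the 7-methoxy group and cannot be reached by the tether, and the central carbon of the diketone could reach C8a only through a four-membered ring. High dilution in buffered AcOH under argon holds back intermolecular Michael addition and quinone–hydroquinone redox exchange.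

Step 4
Reactants: 6 2-(2,6-dimethoxyphenyl)-5,8-dihydroxy-7-methoxy-4H-chromen-4-one
Product: 7 Altisin, 2-(2,6-dimethoxyphenyl)-5-hydroxy-7,8-dimethoxy-4H-chromen-4-one
Conditions: MeI (1.1 equiv), K2CO3 (1.1 equiv), degassed acetone, rt, Ar
Reagents that add atoms: iodomethane, CI
Why: Williamson etherification that is selective for the free 8-OH, because the 5-OH is held in a strong hydrogen bond to the C4 carbonyl and should be neither deprotonated nor alkylated by one equivalent of K2CO3 and MeI at room temperature, as in the partial methylation of other 5-hydroxyflavones.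

**Compound list**

1 | 2'-hydroxy-4',5'-dimethoxyacetophenone (1-(2-hydroxy-4,5-dimethoxyphenyl)ethan-1-one) | CC(=O)c1cc(OC)c(OC)cc1O | starting material
2 | 2,6-dimethoxybenzoyl chloride | COc1cccc(OC)c1C(Cl)=O | starting material
3 | dilithium dianion of 1 (lithium phenoxide and lithium enolate of the methyl ketone) | [Li+].[Li+].C=C([O-])c1cc(OC)c(OC)cc1[O-] | intermediate
4 | 1-(2-hydroxy-4,5-dimethoxyphenyl)-3-(2,6-dimethoxyphenyl)propane-1,3-dione | COc1cccc(OC)c1C(=O)CC(=O)c1cc(OC)c(OC)cc1O | intermediate
5 | 1-(2,6-dimethoxyphenyl)-3-(4-methoxy-3,6-dioxocyclohexa-1,4-dien-1-yl)propane-1,3-dione | O=C1C=C(OC)C(=O)C=C1C(=O)CC(=O)c1c(OC)cccc1OC | intermediate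
6 | 2-(2,6-dimethoxyphenyl)-5,8-dihydroxy-7-methoxy-4H-chromen-4-one | COc1cccc(OC)c1-c1cc(=O)c2c(O)cc(OC)c(O)c2o1 | intermediate
7 | Altisin, 2-(2,6-dimethoxyphenyl)-5-hydroxy-7,8-dimethoxy-4H-chromen-4-one | COc1cccc(OC)c1-c1cc(=O)c2c(O)cc(OC)c(OC)c2o1 | target

**Step count**

Total step count: 4. Longest linear sequence: 4 steps (1 → 4 → 5 → 6 → 7).

**Steps most likely to fail**

Step 3 (the new ring closure). The closure may lose out to redox exchange between hydroquinone already formed and acylquinone not yet reacted, to intermolecular Michael addition of the diketone carbon, or to addition of acetate or water at C8a. The fallback uses known chemistry, sets out from 2 and returns to the route at 7. Ring A is taken with O1 already in place, as 2'-hydroxy-3',4',6'-trimethoxyacetophenone F1. Its dilithium dianion F2 (LiN(SiMe3)2, THF, −78 → −10 °C) is C-acylated with 2 to give 1-(2-hydroxy-3,4,6-trimethoxyphenyl)-3-(2,6-dimethoxyphenyl)propane-1,3-dione F3. Cyclodehydration (cat. H2SO4, AcOH, 95 °C) should give 2-(2,6-dimethoxyphenyl)-5,7,8-trimethoxy-4H-chromen-4-one F4. BCl3 (CH2Cl2, −78 → 0 °C) should then cleave only the methyl ether peri to the carbonyl by chelation-directed demethylation, which gives 7.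

Step 2. PhI(OAc)2 may react at the enolised diketone (α-functionalisation or oxidative closure onto the phenol oxygen) instead of oxidising the chelated phenol, and the acylquinone may close early and be oxidised further by remaining reagent in the aqueous medium. The fallback sets out from 2 and returns at 5; it reaches the quinone from the hydroquinone oxidation level under anhydrous, non-acidic conditions. 2',5'-Dihydroxy-4'-methoxyacetophenone F5, a known compound, is converted with LiN(SiMe3)2 (4.3 equiv, THF, −78 → −10 °C) into its trilithium trianion F6. This is C-acylated with 2 to give 1-(2,5-dihydroxy-4-methoxyphenyl)-3-(2,6-dimethoxyphenyl)propane-1,3-dione F7. Dehydrogenation with Ag2O and Na2SO4 in Et2O at rt, the standard preparation of acylquinones from acylhydroquinones, should give 5 without touching the diketone.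

Step 1. O-acylation of the phenoxide or a second acylation of the product may compete with C-acylation, because the acid chloride is hindered. The fallback sets out from 1 and 2 and returns at 4. Deliberate O-aroylation (2, pyridine, cat. DMAP, 60 °C) gives 2-acetyl-4,5-dimethoxyphenyl 2,6-dimethoxybenzoate F8. Baker–Venkataraman rearrangement (KOtBu, THF, rt), in which the ketone enolate takes the aroyl group from the neighbouring ester oxygen intramolecularly, should then give 4.

Further compounds
F1 | step 3 | 2'-hydroxy-3',4',6'-trimethoxyacetophenone | CC(=O)c1c(O)c(OC)c(OC)cc1OC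
F2 | step 3 | dilithium dianion of F1 | [Li+].[Li+].C=C([O-])c1c([O-])c(OC)c(OC)cc1OC
F3 | step 3 | 1-(2-hydroxy-3,4,6-trimethoxyphenyl)-3-(2,6-dimethoxyphenyl)propane-1,3-dione | COc1cccc(OC)c1C(=O)CC(=O)c1c(O)c(OC)c(OC)cc1OC
F4 | step 3 | 2-(2,6-dimethoxyphenyl)-5,7,8-trimethoxy-4H-chromen-4-one | COc1cccc(OC)c1-c1cc(=O)c2c(OC)cc(OC)c(OC)c2o1
F5 | step 2 | 2',5'-dihydroxy-4'-methoxyacetophenone | CC(=O)c1cc(O)c(OC)cc1O
F6 | step 2 | trilithium trianion of F5 | [Li+].[Li+].[Li+].C=C([O-])c1cc([O-])c(OC)cc1[O-]
F7 | step 2 | 1-(2,5-dihydroxy-4-methoxyphenyl)-3-(2,6-dimethoxyphenyl)propane-1,3-dione | COc1cccc(OC)c1C(=O)CC(=O)c1cc(O)c(OC)cc1O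
F8 | step 1 | 2-acetyl-4,5-dimethoxyphenyl 2,6-dimethoxybenzoate | CC(=O)c1cc(OC)c(OC)cc1OC(=O)c1c(OC)cccc1OC
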